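**Retrosynthetic overview**
1. Target 21 ⇒ 19: the spiro cyclohexane is closed last, by 6-endo attack of the trione-carbon radical on the isopropenyl CH2 with O2 capture (spiro C–C bond and tertiary C–OH in one operation).
2. 19 ⇒ 17 (methyl addition to the cyclopentanone) ⇒ acyl trione 9 + exo-methylene ketone 16 (Michael union).
3. 16 ⇒ Mannich base 14 ⇒ cyclopentenone 10 + isopropenyl Grignard 11 + iminium salt 12 (asymmetric conjugate addition, enolate trapping).
4. 9 ⇒ trione 6 (C-acylation) ⇒ keto ester 3 + acetyl unit (Claisen, then Dieckmann) ⇒ methyl acetoacetate 1 + two prenyl bromide 2.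
5. Ring order: trione ring (step 2); cyclopentane bought in as 10; spiro cyclohexane last (step 7).

Assumption: the target is taken exactly as the given SMILES (enol tautomer as drawn; the spiro descriptor 1S refers to that tautomer), and the ferrocenyl ligand enantiomer that gives the 3S adduct in step 4 is chosen by trial.

**Step 1**
Reactants: 1 methyl 3-oxobutanoate; 2 1-bromo-3-methylbut-2-ene
Product: 3 methyl 2-acetyl-5-methyl-2-(3-methylbut-2-en-1-yl)hex-4-enoate
Conditions: 2 (2.3 equiv), K2CO3 (3 equiv), Bu4NI (5 mol%), DMF, 50 °C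
Reagents that add atoms: 1-bromo-3-methylbut-2-ene (2), CC(C)=CCBr
Why: Acetoacetic ester alkylation run twice: the doubly activated CH2 is alkylated by the reactive allylic bromide and the mono-alkylated ester is deprotonated again under the same conditions, giving the quaternary gem-diprenyl carbon with no stereocentre.

**Step 2**
Reactants: 3 methyl 2-acetyl-5-methyl-2-(3-methylbut-2-en-1-yl)hex-4-enoate; 4 1-acetylimidazole
Product: 6 2,2-bis(3-methylbut-2-en-1-yl)cyclohexane-1,3,5-trione, via dioxo ester 5 (not isolated)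
Conditions: LiN(i-Pr)2 (2.0 equiv), THF, −78 °C; 4 (1.0 equiv), −78 → −20 °C; LiN(i-Pr)2 (2.2 equiv), −78 → 23 °C; 1 M HCl
Reagents that add atoms: 1-acetylimidazole (4), CC(=O)n1ccnc1
Why: The methyl ketone is the only enolisable site of 3, so its kinetic lithium enolate is C-acylated by the acyl imidazole (crossed Claisen) and the 1,3-diketone dianion then attacks the non-enolisable, gem-dialkyl-activated ester through its terminal carbon (Dieckmann-type cyclisation), the acidic trione driving the equilibrium; no stereocentre is formed.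

**Step 3**
Reactants: 6 2,2-bis(3-methylbut-2-en-1-yl)cyclohexane-1,3,5-trione; 7 2-methylpropanoyl chloride
Product: 9 3,5-dihydroxy-2-(2-methylpropanoyl)-6,6-bis(3-methylbut-2-en-1-yl)cyclohexa-2,4-dien-1-one, via enol ester 8 (not isolated)
Conditions: 7 (1.05 equiv), Et3N (2.2 equiv), CH2Cl2, 0 °C; then DMAP (20 mol%), 23 °C; 1 M HCl
Reagents that add atoms: 2-methylpropanoyl chloride (7), CC(C)C(Cl)=O
Why: O-acylation of the vinylogous acid followed by DMAP-mediated O-to-C acyl migration (the enol ester rearrangement used for 2-acylcyclohexane-1,3-diones) gives the C-acyl compound, and because 6 is symmetric both nucleophilic carbons lead to the same product.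

**Step 4**
Reactants: 10 cyclopent-2-en-1-one; 11 (prop-1-en-2-yl)magnesium bromide; 12 N,N-dimethylmethaniminium iodide
Product: 14 (2S,3S)-2-[(dimethylamino)methyl]-3-(prop-1-en-2-yl)cyclopentan-1-one, via magnesium enolate 13 (not isolated)
Conditions: 11 (1.2 equiv), CuBr·SMe2 (5 mol%), 1-[2-(diphenylphosphino)ferrocenyl]ethyldicyclohexylphosphine (6 mol%, the enantiomer of Josiphos that gives the 3S adduct), t-BuOMe, −75 °C; then 12 (1.5 equiv), THF, −75 → 0 °C
Reagents that add atoms: (prop-1-en-2-yl)magnesium bromide (11), CC(=C)[Mg]Br; N,N-dimethylmethaniminium iodide (12), C=[N+](C)C.[I-]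
Why: Copper-catalysed asymmetric conjugate addition of the Grignard reagent sets C3 (S) under control of the chiral ferrocenyl diphosphine, and the regiodefined magnesium enolate is then alkylated by the iminium salt (Mannich reaction) on the face opposite the new isopropenyl group, giving the trans (2S,3S) product.

**Step 5**
Reactants: 9 3,5-dihydroxy-2-(2-methylpropanoyl)-6,6-bis(3-methylbut-2-en-1-yl)cyclohexa-2,4-dien-1-one; 14 (2S,3S)-2-[(dimethylamino)methyl]-3-(prop-1-en-2-yl)cyclopentan-1-one
Product: 17 3,5-dihydroxy-2-(2-methylpropanoyl)-6,6-bis(3-methylbut-2-en-1-yl)-4-{[(1R,5S)-2-oxo-5-(prop-1-en-2-yl)cyclopentyl]methyl}cyclohexa-2,4-dien-1-one, via methiodide 15 (not isolated), via exo-enone 16 (not isolated)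
Conditions: 14, MeI (1.05 equiv), MeCN, 23 °C; then 9 (1.2 equiv), K2CO3 (1.0 equiv), MeCN, 50 °C; pH 5 buffer
Reagents that add atoms: none
Why: Quaternisation makes the amine a leaving group, mild base releases the exo-methylene ketone by E1cB elimination and the soft ring carbon of trione 9 adds to it at once (Michael addition with a Mannich base as vinyl ketone surrogate, as in Robinson annulations); the cyclopentane carbon carrying the new CH2 arm is set by thermodynamic protonation trans to the isopropenyl group (1R,5S).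

**Step 6**
Reactants: 17 (ketone from step 5); 18 methylmagnesium bromide
Product: 19 3,5-dihydroxy-4-{[(1R,2S,5S)-2-hydroxy-2-methyl-5-(prop-1-en-2-yl)cyclopentyl]methyl}-2-(2-methylpropanoyl)-6,6-bis(3-methylbut-2-en-1-yl)cyclohexa-2,4-dien-1-one
Conditions: CeCl3 (4 equiv), 18 (5 equiv), THF, −78 → 0 °C; sat. aq. NH4Cl
Reagents that add atoms: methylmagnesium bromide (18), C[Mg]Br
Why: The two acidic enols are deprotonated first, so the trione is protected as its unreactive dianion, and the weakly basic organocerium reagent then adds 1,2 to the cyclopentanone (Grignard addition under Imamoto conditions) from the face opposite the adjacent CH2 arm, giving the tertiary alcohol (2S) with OH cis to that arm.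

**Step 7**
Reactants: 19 (tertiary alcohol from step 6)
Product: 21 (1S,1'S,3a'S,4'S,7a'R)-1',4,4'-trihydroxy-1',4'-dimethyl-5-(2-methylpropanoyl)-3,3-bis(3-methylbut-2-en-1-yl)-1',2',3',3a',4',5',7',7a'-octahydrospiro[cyclohex-4-ene-1,6'-indene]-2,6-dione (CNP0273836.5), via hydroperoxide 20 (not isolated)
Conditions: Mn(OAc)3·2H2O (20 mol%), air (1 atm), AcOH, 23 °C; then PPh3 (1.5 equiv), 0 °C
Reagents that add atoms: dioxygen, O=O
Why: Proposed new method: trivalent manganese oxidises the enolised trione of 19 to the delocalised radical at ring carbon 4, which closes 6-endo on the CH2 terminus of the isopropenyl group through a chair that keeps the trans cyclopentane arms diequatorial (closest known type: manganese triacetate oxidative cyclisation of 2-alkyl-1,3-dicarbonyl radicals onto 1,1-disubstituted alkenes and the radical cyclisations of dearomatised acylphloroglucinols), and the tertiary radical is then captured by dioxygen on the equatorial face, anti to the ring carbonyl that has just become axial (closest known type: manganese-catalysed aerobic hydroperoxidation of alkenes by 1,3-dicarbonyls), so that C4' is set as S, while the spiro carbon is set as S in the chair that places the metal-chelated acyl-enol flank equatorial and the bare C2 carbonyl axial, the hydroperoxide being reduced by PPh3 with retention.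

**Compound list**
1 | methyl 3-oxobutanoate | CC(=O)CC(=O)OC | starting material
2 | 1-bromo-3-methylbut-2-ene | CC(C)=CCBr | starting material
3 | methyl 2-acetyl-5-methyl-2-(3-methylbut-2-en-1-yl)hex-4-enoate | CC(=O)C(CC=C(C)C)(CC=C(C)C)C(=O)OC | intermediate
4 | 1-acetylimidazole | CC(=O)n1ccnc1 | starting material
5 | methyl 2,2-bis(3-methylbut-2-en-1-yl)-3,5-dioxohexanoate | CC(=O)CC(=O)C(CC=C(C)C)(CC=C(C)C)C(=O)OC | intermediate
6 | 2,2-bis(3-methylbut-2-en-1-yl)cyclohexane-1,3,5-trione | O=C1CC(=O)C(CC=C(C)C)(CC=C(C)C)C(=O)C1 | intermediate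
7 | 2-methylpropanoyl chloride | CC(C)C(Cl)=O | starting material
8 | 4,4-bis(3-methylbut-2-en-1-yl)-3,5-dioxocyclohex-1-en-1-yl 2-methylpropanoate | CC(C)C(=O)OC1=CC(=O)C(CC=C(C)C)(CC=C(C)C)C(=O)C1 | intermediate
9 | 3,5-dihydroxy-2-(2-methylpropanoyl)-6,6-bis(3-methylbut-2-en-1-yl)cyclohexa-2,4-dien-1-one | CC(C)C(=O)C1=C(O)C=C(O)C(CC=C(C)C)(CC=C(C)C)C1=O | intermediate
10 | cyclopent-2-en-1-one | O=C1C=CCC1 | starting material
11 | (prop-1-en-2-yl)magnesium bromide | CC(=C)[Mg]Br | starting material
12 | N,N-dimethylmethaniminium iodide | C=[N+](C)C.[I-] | starting material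
13 | bromomagnesium (3S)-3-(prop-1-en-2-yl)cyclopent-1-en-1-olate | C1=C(O[Mg]Br)CC[C@@H]1C(C)=C | intermediate
14 | (2S,3S)-2-[(dimethylamino)methyl]-3-(prop-1-en-2-yl)cyclopentan-1-one | CN(C)C[C@@H]1[C@H](CCC1=O)C(C)=C | intermediate
15 | N,N,N-trimethyl-1-[(1S,5S)-2-oxo-5-(prop-1-en-2-yl)cyclopentyl]methanaminium iodide | C[N+](C)(C)C[C@@H]1[C@H](CCC1=O)C(C)=C.[I-] | intermediate
16 | (3R)-2-methylidene-3-(prop-1-en-2-yl)cyclopentan-1-one | C=C1[C@H](CCC1=O)C(C)=C | intermediate
17 | 3,5-dihydroxy-2-(2-methylpropanoyl)-6,6-bis(3-methylbut-2-en-1-yl)-4-{[(1R,5S)-2-oxo-5-(prop-1-en-2-yl)cyclopentyl]methyl}cyclohexa-2,4-dien-1-one | CC(C)=CCC1(CC=C(C)C)C(O)=C(C[C@@H]2[C@H](CCC2=O)C(C)=C)C(O)=C(C(=O)C(C)C)C1=O | intermediate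
18 | methylmagnesium bromide | C[Mg]Br | starting material
19 | 3,5-dihydroxy-4-{[(1R,2S,5S)-2-hydroxy-2-methyl-5-(prop-1-en-2-yl)cyclopentyl]methyl}-2-(2-methylpropanoyl)-6,6-bis(3-methylbut-2-en-1-yl)cyclohexa-2,4-dien-1-one | CC(C)=CCC1(CC=C(C)C)C(O)=C(C[C@@H]2[C@H](CC[C@]2(C)O)C(C)=C)C(O)=C(C(=O)C(C)C)C1=O | intermediate
20 | (1S,1'S,3a'S,4'S,7a'R)-4'-hydroperoxy-1',4-dihydroxy-1',4'-dimethyl-5-(2-methylpropanoyl)-3,3-bis(3-methylbut-2-en-1-yl)-1',2',3',3a',4',5',7',7a'-octahydrospiro[cyclohex-4-ene-1,6'-indene]-2,6-dione | CC(C)=CCC1(CC=C(C)C)C(=O)[C@@]2(C[C@@H]3[C@H](CC[C@]3(C)O)[C@@](C)(OO)C2)C(=O)C(C(=O)C(C)C)=C1O | intermediate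
21 | (1S,1'S,3a'S,4'S,7a'R)-1',4,4'-trihydroxy-1',4'-dimethyl-5-(2-methylpropanoyl)-3,3-bis(3-methylbut-2-en-1-yl)-1',2',3',3a',4',5',7',7a'-octahydrospiro[cyclohex-4-ene-1,6'-indene]-2,6-dione | CC(C)=CCC1(CC=C(C)C)C(=O)[C@@]2(C[C@@H]3[C@H](CC[C@]3(C)O)[C@@](C)(O)C2)C(=O)C(C(=O)C(C)C)=C1O | target

**Step count**
Total: 7 steps. Longest linear sequence: 6 steps (1, 2, 3, 5, 6, 7); step 4 is the one-step side branch.

**Steps most likely to fail, with fallbacks**

Step 7. The radical at ring carbon 4 of 19 has three ways to go wrong. It can be oxygenated directly, as in the air oxidation of hop β-acids. It can close 5-exo on one of the geminal prenyl groups to a bicyclo[3.2.1]octane, as in the ialibinone series. And the preference between the two spiro epimers is expected to be modest, so the unwanted epimer may have to be removed by chromatography. Air rather than pure oxygen is used to favour the unimolecular ring closure over oxygenation at carbon 4. Fallback: set out from 19 under argon with PhI(OAc)2 (1.1 equiv) and TEMPO (3 equiv) in THF at −78 → 0 °C. The nitroxide generates the same radical without dioxygen and, being in excess, captures the cyclised tertiary radical on the equatorial face to give the O-(2,2,6,6-tetramethylpiperidin-1-yl) alkoxyamine F1. Zn dust in AcOH/THF then cleaves the N–O bond, and the route is rejoined at 21.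

Step 4. Copper-catalysed asymmetric addition of an alkenyl Grignard reagent to cyclopentenone is less secure in enantioselectivity and 1,4-selectivity than the alkyl cases, and the Mannich base is prone to elimination. Fallback: set out from 10 with 11 and CuI (10 mol%) without chiral ligand, then 12, to give the racemic trans Mannich base F2. Resolve it by crystallisation with the appropriate enantiomer of O,O'-di-p-toluoyltartaric acid as the di-p-toluoyltartrate salt F3. Aqueous NaHCO3 liberates the free base, and the route is rejoined at 14.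

Step 6. The cyclopentanone may enolise, and magnesium bound to the neighbouring enolate may deliver the methyl group to the wrong face. Fallback: set out from 17 with trimethylsulfonium iodide and KN(SiMe3)2 (3.3 equiv) in THF at −10 °C. Methylene transfer, again anti to the CH2 arm, gives the spiro-epoxide F4. LiEt3BH then opens the epoxide at its CH2 carbon to the same tertiary alcohol, and the route is rejoined at 19.

**Further compounds**
F1 | step 7 | (1S,1'S,3a'S,4'S,7a'R)-1',4-dihydroxy-1',4'-dimethyl-5-(2-methylpropanoyl)-3,3-bis(3-methylbut-2-en-1-yl)-4'-[(2,2,6,6-tetramethylpiperidin-1-yl)oxy]-1',2',3',3a',4',5',7',7a'-octahydrospiro[cyclohex-4-ene-1,6'-indene]-2,6-dione | CC(C)=CCC1(CC=C(C)C)C(=O)[C@@]2(C[C@@H]3[C@H](CC[C@]3(C)O)[C@@](C)(ON4C(C)(C)CCCC4(C)C)C2)C(=O)C(C(=O)C(C)C)=C1O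
F2 | step 4 | racemic trans-2-[(dimethylamino)methyl]-3-(prop-1-en-2-yl)cyclopentan-1-one (1:1 mixture of 2S,3S and 2R,3R) | CN(C)C[C@@H]1[C@H](CCC1=O)C(C)=C.CN(C)C[C@H]1[C@@H](CCC1=O)C(C)=C
F3 | step 4 | (2S,3S)-2-[(dimethylamino)methyl]-3-(prop-1-en-2-yl)cyclopentan-1-one 2,3-bis[(4-methylbenzoyl)oxy]butanedioic acid salt (one enantiomer of the acid, drawn without its configuration) | CN(C)C[C@@H]1[C@H](CCC1=O)C(C)=C.OC(=O)C(OC(=O)c1ccc(C)cc1)C(OC(=O)c1ccc(C)cc1)C(O)=O
F4 | step 6 | 3,5-dihydroxy-2-(2-methylpropanoyl)-6,6-bis(3-methylbut-2-en-1-yl)-4-{[(3S,4R,5S)-5-(prop-1-en-2-yl)-1-oxaspiro[2.4]heptan-4-yl]methyl}cyclohexa-2,4-dien-1-one | CC(C)=CCC1(CC=C(C)C)C(O)=C(C[C@@H]2[C@H](CC[C@@]23CO3)C(C)=C)C(O)=C(C(=O)C(C)C)C1=O
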